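## Structural features

8-Hydroxypinoresinol is a 2,6-diaryl-3,7-dioxabicyclo[3.3.0]octane. Ring A (O, C7', C8', C8, C9) and ring B (O, C7, C8, C8', C9') are cis-fused through the C8–C8' bond, and each carries a 4-hydroxy-3-methoxyphenyl group on its benzylic carbon. The four stereocentres C7, C8, C8' and C7' are contiguous, (7R,8S,7'S,8'R); both aryl groups sit on the convex face and the C8 hydroxyl is cis to H8'. The tertiary hydroxyl at C8 removes the twofold symmetry of the pinoresinol core, so the two halves cannot be made in the same way. The fragile sites are the p-hydroxybenzylic ether carbons C7 and C7', which ionise under acid to quinone-methide-like cations (epimerisation, ring opening, hydrogenolysis), and the free phenols. The real difficulty is the fully substituted carbinol C8: its configuration must be set relative to C8' while two nearly identical oxygen-bearing one-carbon arms, C7 and C9, are told apart. C8 with its own oxygen and its oxygenated neighbours C7 and C9 is a masked 3-substituted oxetan-3-ol. The key step uses this: a hydroxyl on C7' is placed to reach one oxetane methylene through a five-membered transition state, which closes ring A and leaves the other methylene as C7.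

## Logic of the disconnections

20 from 18: the O–Si bond at C8 and the two aryl O–acyl bonds are cut. The phenols stay as electron-poor esters to the end so that C7 and C7' do not ionise in the acidic steps. The demand on the forward step is a non-acidic, non-epimerising global deprotection.

18 from 17 from 16: the two C9'–H bonds are cut, returning C9' to the acyl oxidation level. This turns ring B into a lactone that an acyl donor on C8' can form. The forward steps must reduce a lactone in the presence of two aryl esters and then reduce a lactol without ionising two benzylic ethers.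

16 from 11 and 14 (made from 13): the C7–aryl bond and the O–C9' bond of ring B are cut. The second arene becomes a separate nucleophile and ring B closes by acyl transfer with the auxiliary as leaving group. The forward step must attack the correct face of the C7 formyl group (chelation sense, not Felkin–Anh sense) and the reagent must tolerate two esters and an imide.

11 from 10: only the oxidation level of C7 changes. The oxidant must be neutral, because 10 carries a hydroxyl cis to an acyl imide.

10 from 9 (key disconnection): the O–C9 bond of ring A is cut and C9 and C7 are rejoined through one oxygen as an oxetane. C8 then ceases to be stereogenic, and C7, C8, C9 with all three oxygens come from one symmetrical three-carbon ketone. The forward step must choose the correct one of two diastereotopic methylenes (silyloxy trans to the C8' acyl group), must not ionise C7', and must not let the freed hydroxyl acylate on the imide.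

9 from 7 and 2: the C7'–C8' bond is cut as an auxiliary-controlled syn aldol. A check of the descriptors confirms that the (S)-benzyl auxiliary in the syn mode delivers C7'(S) and C8'(R), and that the syn relation places the aryl group trans to the acyl group once ring A is closed. The forward step needs enolisation next to a quaternary, β-silyloxy carbon without β-elimination and without harm to the oxetane.

7 from 6 from 3 and 4: the O–Si bond and the C8–C8' bond are cut. Because 4 is symmetrical, the acetate aldol creates no stereocentre, so its usual lack of selectivity does not matter. The forward step must avoid retro-aldol and attack of the tertiary alkoxide on the auxiliary.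

2 from 1 and 13 from 12: the aryl O–acyl bonds are cut; both are simple phenol acylations.

## Other disconnections considered

Alternative 1: Both ring C–O bonds at the primary carbons (O–C9 and O–C9') are cut, leading to the acyclic (7R,8S,7'S,8'R)-pentaol A2 with benzyl-protected phenols. In the forward step methanesulfonyl chloride in pyridine would sulfonylate the two primary hydroxyls, and the C7' and C7 hydroxyls would displace them in two 5-exo-tet closures to give the dibenzyl ether A1.
- In its favour: the closure is stereoconservative and regiochemically unambiguous, since each secondary hydroxyl reaches only one primary carbon through a five-membered transition state. It closes both rings in one operation and needs no choice between diastereotopic groups. On predictability of the ring-forming event it is better than the chosen plan.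
- Against it here: it makes no C–C bond and no stereocentre, so all four stereocentres, including the tertiary carbinol, must already be present in A2, and making A2 is the actual problem. The electron-rich benzyloxyaryl carbinols can be sulfonylated or chlorinated at C7/C7' and then epimerise by an SN1 path. The final hydrogenolysis that converts A1 to the target must spare two benzylic ring C–O bonds.
- Comparison: the endgame from A2 is shorter than that of the chosen plan (about two steps against six), but the route to A2 is likely to be as long as or longer than the whole chosen sequence. Unlike the chosen plan, it does not draw on the oxetanol pattern at C8.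

Alternative 2: The C7–C8 and C7'–C8' bonds are cut, leading to the succinyl bis-imide A4 and two molecules of 4-benzyloxy-3-methoxybenzaldehyde A5. In the forward step a twofold boron syn-aldol would give the C2-symmetric adduct A3.
- In its favour: it forms two C–C bonds and four stereocentres in one flask from two simple partners and uses the hidden twofold symmetry of the carbon skeleton. In bonds and stereocentres per step it is clearly better than the chosen key step, which forms one bond and one stereocentre.
- Against it here: A3 carries hydrogen at C8, so the tertiary hydroxyl, the feature that distinguishes the target from pinoresinol, still has to be introduced later with retention at a tertiary centre. Double enolisation of a succinyl unit places two enolates on adjacent carbons and is not routine. The first aldolate can lactonise onto the second imide, which would remove the control element for the second addition. The second aldol must occur next to a newly formed, branched stereocentre.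
- Comparison: the carbon skeleton would be reached in fewer steps than in the chosen plan, but the chosen plan has the C8 oxygen in place from the first step. Since either C8 or C8' of a symmetric intermediate could be hydroxylated with the same result, the alternative is equal on the question of which position to oxidise, but worse on how to do it.

Alternative 3: The C9'–C8' bond of ring B and the C7'–O bond of ring A are cut, leading to the chloromethyl ether A7, a styrene with C7 and C8 already set and C8 protected as its acetate. In the forward step SnCl4 would ionise A7 to a methylene oxocarbenium ion, the styrene carbon C8' would attack it, and the C9 silyl ether oxygen would capture the benzylic cation at C7' to give the acetate A6.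
- In its favour: one operation closes both rings, makes a C–C bond and sets C8' and C7'. The tertiary carbinol is present from the start. The differential phenol protection (pivalate on the C7 arene, silyl ether on the styrene arene) steers ionisation to the right benzylic carbon. In rings and stereocentres per step it is better than the chosen key step.
- Against it here: the configuration at C8' and C7' would rest on conformational preferences of a cationic cascade and on capture of a planar benzylic cation. The C8 acetate is a neighbouring group that can capture the same cation. The aryl silyl ether and the benzylic ether at C7 must survive SnCl4. A7 itself needs two stereocentres, a chloromethyl ether on a hindered benzylic alcohol and a styrene on a quaternary carbon.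
- Comparison: the chosen plan forms less per step but relies on a closed-shell SN2 opening with an auxiliary-derived neighbour, whereas the alternative relies on the fate of two successive cations. In step count the two are probably equal.

Key step: step 5

Assumption: the hand of the binaphthyl phosphoric acid that matches the substrate in step 5 cannot be deduced reliably on paper. The route is written with TRIP, 3,3'-bis(2,4,6-triisopropylphenyl)-1,1'-binaphthyl-2,2'-diyl hydrogen phosphate, and the enantiomer that proves to be the matched one is meant.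

## Route

Step 1
Reactants: 1 vanillin
Product: 2 4-formyl-2-methoxyphenyl pivalate
Conditions: PivCl, Et3N, DMAP (cat.), CH2Cl2, 0 °C → rt
Reagents that add atoms: pivaloyl chloride CC(C)(C)C(=O)Cl
Why: DMAP-catalysed acylation of a phenol; the hindered ester makes the arene about as electron-poor as phenyl, which later keeps the C7' carbinol from ionising, and it survives boron triflate, mild acid and organozinc reagents.

Step 2
Reactants: 3 (S)-3-acetyl-4-benzyloxazolidin-2-one; 4 oxetan-3-one
Product: 6 (S)-4-benzyl-3-[2-(3-hydroxyoxetan-3-yl)acetyl]oxazolidin-2-one, via lithium enolate 5 (not isolated)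
Conditions: LiN(iPr)2, THF, −78 °C; then 4; AcOH, −78 °C
Reagents that add atoms: none
Why: Acetate aldol addition of a lithium imide enolate to a strained and therefore very electrophilic ketone; the ketone is symmetrical, so no stereocentre arises and the low selectivity of acetate aldols is irrelevant; the cold acidic quench forestalls retro-aldol and attack of the tertiary alkoxide on the auxiliary carbonyl.

Step 3
Reactants: 6 (S)-4-benzyl-3-[2-(3-hydroxyoxetan-3-yl)acetyl]oxazolidin-2-one
Product: 7 (S)-4-benzyl-3-{2-[3-(triethylsilyloxy)oxetan-3-yl]acetyl}oxazolidin-2-one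
Conditions: Et3SiOTf, 2,6-lutidine, CH2Cl2, −78 → 0 °C
Reagents that add atoms: triethylsilyl trifluoromethanesulfonate CC[Si](CC)(CC)OS(=O)(=O)C(F)(F)F
Why: Silyl triflate and a hindered pyridine silylate tertiary aldol hydroxyls at low temperature without retro-aldol; triethylsilyl is kept because it is robust enough for the following acid, oxidation and hydride steps yet small enough to chelate a metal in step 8 and to be removed by fluoride at the end.

Step 4
Reactants: 7 (S)-4-benzyl-3-{2-[3-(triethylsilyloxy)oxetan-3-yl]acetyl}oxazolidin-2-one; 2 4-formyl-2-methoxyphenyl pivalate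
Product: 9 (S)-4-benzyl-3-{(2R,3S)-3-hydroxy-3-(3-methoxy-4-pivaloyloxyphenyl)-2-[3-(triethylsilyloxy)oxetan-3-yl]propanoyl}oxazolidin-2-one, via dibutylboron enolate 8 (not isolated)
Conditions: Bu2BOTf, iPr2NEt, CH2Cl2, −78 → 0 °C; then 2, −78 → 0 °C; pH 7 buffer, MeOH, H2O2, 0 °C
Reagents that add atoms: none
Why: Evans syn aldol: the (Z)-boron enolate reacts through a chair Zimmerman–Traxler transition state with the auxiliary carbonyl opposed to the enolate oxygen, so the aldehyde adds to the face away from the benzyl group and sets C8'(R) and C7'(S) in the syn relation; boron enolates of β-silyloxy imides are slow to undergo β-elimination, and the oxetane meets no competent nucleophile at this temperature.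

Step 5
Reactants: 9 (S)-4-benzyl-3-{(2R,3S)-3-hydroxy-3-(3-methoxy-4-pivaloyloxyphenyl)-2-[3-(triethylsilyloxy)oxetan-3-yl]propanoyl}oxazolidin-2-one
Product: 10 (S)-4-benzyl-3-{[(2S,3R,4R)-4-(hydroxymethyl)-2-(3-methoxy-4-pivaloyloxyphenyl)-4-(triethylsilyloxy)tetrahydrofuran-3-yl]carbonyl}oxazolidin-2-one
Conditions: the matched enantiomer of TRIP (10 mol %), PhMe, 40 °C
Reagents that add atoms: none
Why: The phosphoric acid hydrogen-bonds the oxetane oxygen through P–OH and the C7' hydroxyl through P=O, so that this hydroxyl attacks one oxetane methylene from the rear in an SN2 opening driven by release of four-ring strain; the attacked methylene becomes C9 and the other is set free as the C7 hydroxymethyl group. The closest known reaction type is the Brønsted-acid-catalysed intramolecular opening of 3,3-disubstituted oxetanes by a hydroxyl on a two-atom tether, including desymmetrising versions with binaphthyl phosphoric acids, which gives 3-(hydroxymethyl)tetrahydrofurans. Ring A closes in the 5-exo-tet mode, with O, C7', C8', C8 and C9 in the ring and the leaving oxygen outside it. The new stereocentre C8 is decided by which of the two diastereotopic methylenes is attacked; the wanted path leaves the unreacted arm cis to the C8' acyl group and the silyloxy group trans to it. In the transition state the acyl group on C8' must lie next to either the tied-back oxetane methylene or the triethylsilyloxy group; the former is expected to be less crowded and brings the imide carbonyl close to the protonated oxetane oxygen, and the matched hand of the chiral acid is meant to reinforce this bias. The step also needs the hydroxyl to win over the imide carbonyl oxygen as nucleophile and the freed primary hydroxyl not to acylate on the cis imide; a Brønsted acid that does not chelate and activate the imide, a non-polar solvent and use of 10 without storage serve this. Ionisation of the C7' carbinol is held back by the pivalate on its arene, and C7' and C8' are not touched.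

Step 6
Reactants: 10 (S)-4-benzyl-3-{[(2S,3R,4R)-4-(hydroxymethyl)-2-(3-methoxy-4-pivaloyloxyphenyl)-4-(triethylsilyloxy)tetrahydrofuran-3-yl]carbonyl}oxazolidin-2-one
Product: 11 (S)-4-benzyl-3-{[(2S,3R,4S)-4-formyl-2-(3-methoxy-4-pivaloyloxyphenyl)-4-(triethylsilyloxy)tetrahydrofuran-3-yl]carbonyl}oxazolidin-2-one
Conditions: Dess–Martin periodinane, NaHCO3, CH2Cl2, 0 °C → rt
Reagents that add atoms: none
Why: Buffered Dess–Martin oxidation of a neopentyl-type primary alcohol; the aldehyde has no α-hydrogen and cannot epimerise, and removing the hydroxyl ends the risk of acyl transfer to the imide (the descriptor at C8 changes only because the priorities change).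

Step 7
Reactants: 12 4-bromo-2-methoxyphenol
Product: 13 4-bromo-2-methoxyphenyl pivalate
Conditions: PivCl, Et3N, DMAP (cat.), CH2Cl2, 0 °C → rt
Reagents that add atoms: pivaloyl chloride CC(C)(C)C(=O)Cl
Why: Same phenol acylation as in step 1; the pivalate keeps the second arene electron-poor for the acidic reduction in step 10 and is tolerated by zinc reagents.

Step 8
Reactants: 13 4-bromo-2-methoxyphenyl pivalate; 11 (S)-4-benzyl-3-{[(2S,3R,4S)-4-formyl-2-(3-methoxy-4-pivaloyloxyphenyl)-4-(triethylsilyloxy)tetrahydrofuran-3-yl]carbonyl}oxazolidin-2-one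
Product: 16 (3R,3aS,6S,6aR)-3,6-bis(3-methoxy-4-pivaloyloxyphenyl)-3a-(triethylsilyloxy)tetrahydro-1H,3H-furo[3,4-c]furan-1-one, via arylzinc chloride 14 (not isolated), via chlorozinc alkoxide adduct 15 (not isolated)
Conditions: 13, Mg, LiCl, ZnCl2, THF, 25 °C; then 11, 0 → 40 °C
Reagents that add atoms: none
Why: Magnesium insertion with in situ transmetalation gives an ester-tolerant arylzinc halide whose addition to aldehydes is accelerated by the magnesium halide formed beside it; the divalent magnesium or zinc centre is expected to bridge the formyl oxygen and the small triethylsilyloxy oxygen (Cram chelate), so the aryl group enters from the C9 side, away from the C8' acyl substituent, and sets C7(R) with the arene cis to the silyloxy group, whereas Felkin–Anh attack would give the other epimer. The resulting alkoxide then acylates on the cis imide (5-exo-trig), closing ring B as the lactone and releasing the auxiliary.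

Step 9
Reactants: 16 (3R,3aS,6S,6aR)-3,6-bis(3-methoxy-4-pivaloyloxyphenyl)-3a-(triethylsilyloxy)tetrahydro-1H,3H-furo[3,4-c]furan-1-one
Product: 17 (3R,3aS,6S,6aR)-3,6-bis(3-methoxy-4-pivaloyloxyphenyl)-3a-(triethylsilyloxy)tetrahydro-1H,3H-furo[3,4-c]furan-1-ol (both anomers)
Conditions: Sia2BH (from BH3·THF and 2-methylbut-2-ene), THF, 0 °C → rt; pH 7 buffer, H2O2, 0 °C
Reagents that add atoms: none
Why: Disiamylborane reduces γ-lactones to lactols and stops there while leaving carboxylic esters untouched, so the two aryl pivalates, which an aluminium hydride would cleave, are kept; the anomeric centre is removed in the next step and needs no control.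

Step 10
Reactants: 17 (3R,3aS,6S,6aR)-3,6-bis(3-methoxy-4-pivaloyloxyphenyl)-3a-(triethylsilyloxy)tetrahydro-1H,3H-furo[3,4-c]furan-1-ol
Product: 18 (1S,3aS,4R,6aR)-1,4-bis(3-methoxy-4-pivaloyloxyphenyl)-3a-(triethylsilyloxy)tetrahydro-1H,3H-furo[3,4-c]furan
Conditions: Et3SiH, BF3·OEt2, CH2Cl2, −78 → −40 °C
Reagents that add atoms: none
Why: Ionic hydrogenation of a lactol: BF3 ionises the hemiacetal to a cyclic oxocarbenium ion that the silane reduces to the C9' methylene, so no stereocentre is made; the acetal ionises far more readily than the two benzylic ethers, whose arenes are deactivated by the pivalates, and the low temperature spares the tertiary silyl ether.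

Step 11
Reactants: 18 (1S,3aS,4R,6aR)-1,4-bis(3-methoxy-4-pivaloyloxyphenyl)-3a-(triethylsilyloxy)tetrahydro-1H,3H-furo[3,4-c]furan
Product: 20 8-hydroxypinoresinol, via 8-hydroxypinoresinol dipivalate 19 (not isolated)
Conditions: Bu4NF, THF, 0 °C → rt; then K2CO3, MeOH, rt; aq. NH4Cl
Reagents that add atoms: none
Why: Fluoride cleaves the tertiary triethylsilyl ether and carbonate-mediated methanolysis then removes both aryl pivalates in the same flask; both stages are basic and cold enough that the benzylic ethers neither ionise nor epimerise, and no stereocentre is touched.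

## Compound list

1 | vanillin (4-hydroxy-3-methoxybenzaldehyde) | COc1cc(C=O)ccc1O | starting material
2 | 4-formyl-2-methoxyphenyl pivalate | COc1cc(C=O)ccc1OC(=O)C(C)(C)C | intermediate
3 | (S)-3-acetyl-4-benzyloxazolidin-2-one | CC(=O)N1[C@@H](Cc2ccccc2)COC1=O | starting material
4 | oxetan-3-one | O=C1COC1 | starting material
5 | lithium enolate of 3, lithium 1-[(S)-4-benzyl-2-oxooxazolidin-3-yl]ethenolate | [Li]OC(=C)N1[C@@H](Cc2ccccc2)COC1=O | intermediate (not isolated)
6 | (S)-4-benzyl-3-[2-(3-hydroxyoxetan-3-yl)acetyl]oxazolidin-2-one | O=C(CC1(O)COC1)N1[C@@H](Cc2ccccc2)COC1=O | intermediate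
7 | (S)-4-benzyl-3-{2-[3-(triethylsilyloxy)oxetan-3-yl]acetyl}oxazolidin-2-one | O=C(CC1(O[Si](CC)(CC)CC)COC1)N1[C@@H](Cc2ccccc2)COC1=O | intermediate
8 | (Z)-dibutylboron enolate of 7 | O=C1OC[C@H](Cc2ccccc2)N1/C(OB(CCCC)CCCC)=C/C1(O[Si](CC)(CC)CC)COC1 | intermediate (not isolated)
9 | (S)-4-benzyl-3-{(2R,3S)-3-hydroxy-3-(3-methoxy-4-pivaloyloxyphenyl)-2-[3-(triethylsilyloxy)oxetan-3-yl]propanoyl}oxazolidin-2-one | O=C1OC[C@H](Cc2ccccc2)N1C(=O)[C@H]([C@H](O)c1ccc(OC(=O)C(C)(C)C)c(OC)c1)C1(O[Si](CC)(CC)CC)COC1 | intermediate (key-step precursor)
10 | (S)-4-benzyl-3-{[(2S,3R,4R)-4-(hydroxymethyl)-2-(3-methoxy-4-pivaloyloxyphenyl)-4-(triethylsilyloxy)tetrahydrofuran-3-yl]carbonyl}oxazolidin-2-one | O=C1OC[C@H](Cc2ccccc2)N1C(=O)[C@@H]1[C@@H](c2ccc(OC(=O)C(C)(C)C)c(OC)c2)OC[C@]1(O[Si](CC)(CC)CC)CO | intermediate (key-step product)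
11 | (S)-4-benzyl-3-{[(2S,3R,4S)-4-formyl-2-(3-methoxy-4-pivaloyloxyphenyl)-4-(triethylsilyloxy)tetrahydrofuran-3-yl]carbonyl}oxazolidin-2-one | O=C1OC[C@H](Cc2ccccc2)N1C(=O)[C@@H]1[C@@H](c2ccc(OC(=O)C(C)(C)C)c(OC)c2)OC[C@]1(O[Si](CC)(CC)CC)C=O | intermediate
12 | 4-bromo-2-methoxyphenol | COc1cc(Br)ccc1O | starting material
13 | 4-bromo-2-methoxyphenyl pivalate | COc1cc(Br)ccc1OC(=O)C(C)(C)C | intermediate
14 | (3-methoxy-4-pivaloyloxyphenyl)zinc chloride | COc1cc([Zn]Cl)ccc1OC(=O)C(C)(C)C | intermediate (not isolated)
15 | (S)-4-benzyl-3-{[(2S,3R,4S)-4-[(R)-hydroxy(3-methoxy-4-pivaloyloxyphenyl)methyl]-2-(3-methoxy-4-pivaloyloxyphenyl)-4-(triethylsilyloxy)tetrahydrofuran-3-yl]carbonyl}oxazolidin-2-one, present as its chlorozinc alkoxide (drawn as the alcohol) | O=C1OC[C@H](Cc2ccccc2)N1C(=O)[C@@H]1[C@@H](c2ccc(OC(=O)C(C)(C)C)c(OC)c2)OC[C@]1(O[Si](CC)(CC)CC)[C@H](O)c1ccc(OC(=O)C(C)(C)C)c(OC)c1 | intermediate (not isolated)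
16 | (3R,3aS,6S,6aR)-3,6-bis(3-methoxy-4-pivaloyloxyphenyl)-3a-(triethylsilyloxy)tetrahydro-1H,3H-furo[3,4-c]furan-1-one | COc1cc([C@H]2OC[C@]3(O[Si](CC)(CC)CC)[C@@H](c4ccc(OC(=O)C(C)(C)C)c(OC)c4)OC(=O)[C@H]23)ccc1OC(=O)C(C)(C)C | intermediate
17 | (3R,3aS,6S,6aR)-3,6-bis(3-methoxy-4-pivaloyloxyphenyl)-3a-(triethylsilyloxy)tetrahydro-1H,3H-furo[3,4-c]furan-1-ol, both anomers | COc1cc([C@H]2OC[C@]3(O[Si](CC)(CC)CC)[C@@H](c4ccc(OC(=O)C(C)(C)C)c(OC)c4)OC(O)[C@H]23)ccc1OC(=O)C(C)(C)C | intermediate
18 | (1S,3aS,4R,6aR)-1,4-bis(3-methoxy-4-pivaloyloxyphenyl)-3a-(triethylsilyloxy)tetrahydro-1H,3H-furo[3,4-c]furan | COc1cc([C@H]2OC[C@]3(O[Si](CC)(CC)CC)[C@@H](c4ccc(OC(=O)C(C)(C)C)c(OC)c4)OC[C@H]23)ccc1OC(=O)C(C)(C)C | intermediate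
19 | 8-hydroxypinoresinol dipivalate, (1S,3aS,4R,6aR)-1,4-bis(3-methoxy-4-pivaloyloxyphenyl)tetrahydro-1H,3H-furo[3,4-c]furan-3a-ol | COc1cc([C@H]2OC[C@]3(O)[C@@H](c4ccc(OC(=O)C(C)(C)C)c(OC)c4)OC[C@H]23)ccc1OC(=O)C(C)(C)C | intermediate (not isolated)
20 | 8-hydroxypinoresinol, (1S,3aS,4R,6aR)-1,4-bis(4-hydroxy-3-methoxyphenyl)tetrahydro-1H,3H-furo[3,4-c]furan-3a-ol | COc1cc([C@H]2OC[C@]3(O)[C@@H](c4ccc(O)c(OC)c4)OC[C@H]23)ccc1O | target

## Step count and least certain steps

Total: 11 steps. Longest linear sequence: 9 steps (from 3 through steps 2, 3, 4, 5, 6, 8, 9, 10 and 11 to 20).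

Step 5 (key step). The most likely failure is insufficient discrimination between the two diastereotopic oxetane methylenes: the steric difference between a tied-back methylene and a silyloxy group next to the acyl substituent is small, and the matched hand of the acid is not known in advance. A second risk is acyl transfer of the freed hydroxymethyl group onto the cis imide. The route has one safeguard: a C8 epimer cannot form the cis-fused lactone in step 8 and would be removed there.

The fallback replaces control by an external acid with control by an internal chelate and sets out from 9.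
- Transamination (Me(MeO)NH·HCl, AlMe3, CH2Cl2, −20 → 0 °C) would give the N-methoxy-N-methylamide F1 and return the auxiliary.
- Sc(OTf)3 (cat., CH2Cl2, 0 °C) bound to the amide carbonyl can reach the oxetane oxygen only in the rotamer that leads to the wanted epimer. It should therefore deliver the ring A amide alcohol F2, in which the amide is too poor an acyl donor for the neutral hydroxyl.
- Dess–Martin oxidation would give the aldehyde F3.
- Addition of 14 as in step 8 would give the hydroxy amide F4.
- Camphorsulfonic acid in warm toluene would lactonise F4 with loss of the hydroxylamine, and the route is rejoined at 16.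

Step 8. The most likely failure is addition with the wrong facial sense: if the triethylsilyl ether does not chelate, the Felkin–Anh pathway places the new arene on the concave face. Slow addition to the neopentyl-type aldehyde is a second risk.

The fallback replaces silyl-ether chelation by alkoxide chelation and sets out from 11.
- HF·pyridine (THF, 0 °C) would give the α-hydroxy aldehyde F5.
- One equivalent of iPrMgCl at −78 °C would turn F5 into a magnesium alkoxide that holds the formyl oxygen in a five-membered chelate. Addition of 14 would then give the diol imide F6.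
- F6 would close in the flask to the hydroxy lactone F7.
- Sia2BH would give the lactol F8.
- Et3SiH/BF3·OEt2 at −78 °C would reduce F8, and the route is rejoined at 19, which the carbonate methanolysis of step 11 converts to 20.

Step 9. The most likely failure is incomplete hydride transfer from the bulky borane to a lactone carbonyl flanked by a ring-fusion carbon.

The fallback gives up the phenol protection early and sets out from 16.
- Excess iBu2AlH (CH2Cl2, −78 °C) would reduce the lactone and cleave both pivalates, giving the diphenolic lactol F9.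
- Et3SiH/BF3·OEt2 at −78 °C would give 8-O-triethylsilyl-8-hydroxypinoresinol F10.
- Bu4NF would return the route at 20.

Step 10. The most likely failure is ionisation of a benzylic C–O bond (C7–O or C7'–O) by BF3 alongside the wanted ionisation of the lactol. This would cause epimerisation or reductive ring opening, and the tertiary silyl ether could also be lost.

The fallback closes ring B by displacement instead of by reduction of an oxocarbenium ion and sets out from 17.
- NaBH4 (MeOH/THF, 0 °C) would reduce the open hydroxy aldehyde form to the diol F11.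
- MsCl in pyridine would sulfonylate the primary hydroxyl to give the mesylate F12.
- The C7 hydroxyl would displace the mesylate in the flask (5-exo-tet, no stereocentre involved), and the route is rejoined at 18.

## Further compounds

F1 | step 5 | (2R,3S)-3-hydroxy-N-methoxy-N-methyl-3-(3-methoxy-4-pivaloyloxyphenyl)-2-[3-(triethylsilyloxy)oxetan-3-yl]propanamide | CON(C)C(=O)[C@H]([C@H](O)c1ccc(OC(=O)C(C)(C)C)c(OC)c1)C1(O[Si](CC)(CC)CC)COC1
F2 | step 5 | (2S,3R,4R)-4-(hydroxymethyl)-N-methoxy-N-methyl-2-(3-methoxy-4-pivaloyloxyphenyl)-4-(triethylsilyloxy)tetrahydrofuran-3-carboxamide | CON(C)C(=O)[C@@H]1[C@@H](c2ccc(OC(=O)C(C)(C)C)c(OC)c2)OC[C@]1(O[Si](CC)(CC)CC)CO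
F3 | step 5 | (2S,3R,4S)-4-formyl-N-methoxy-N-methyl-2-(3-methoxy-4-pivaloyloxyphenyl)-4-(triethylsilyloxy)tetrahydrofuran-3-carboxamide | CON(C)C(=O)[C@@H]1[C@@H](c2ccc(OC(=O)C(C)(C)C)c(OC)c2)OC[C@]1(O[Si](CC)(CC)CC)C=O
F4 | step 5 | (2S,3R,4S)-4-[(R)-hydroxy(3-methoxy-4-pivaloyloxyphenyl)methyl]-N-methoxy-N-methyl-2-(3-methoxy-4-pivaloyloxyphenyl)-4-(triethylsilyloxy)tetrahydrofuran-3-carboxamide | CON(C)C(=O)[C@@H]1[C@@H](c2ccc(OC(=O)C(C)(C)C)c(OC)c2)OC[C@]1(O[Si](CC)(CC)CC)[C@H](O)c1ccc(OC(=O)C(C)(C)C)c(OC)c1
F5 | step 8 | (S)-4-benzyl-3-{[(2S,3R,4S)-4-formyl-4-hydroxy-2-(3-methoxy-4-pivaloyloxyphenyl)tetrahydrofuran-3-yl]carbonyl}oxazolidin-2-one | O=C1OC[C@H](Cc2ccccc2)N1C(=O)[C@@H]1[C@@H](c2ccc(OC(=O)C(C)(C)C)c(OC)c2)OC[C@]1(O)C=O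
F6 | step 8 | (S)-4-benzyl-3-{[(2S,3R,4S)-4-hydroxy-4-[(R)-hydroxy(3-methoxy-4-pivaloyloxyphenyl)methyl]-2-(3-methoxy-4-pivaloyloxyphenyl)tetrahydrofuran-3-yl]carbonyl}oxazolidin-2-one | O=C1OC[C@H](Cc2ccccc2)N1C(=O)[C@@H]1[C@@H](c2ccc(OC(=O)C(C)(C)C)c(OC)c2)OC[C@]1(O)[C@H](O)c1ccc(OC(=O)C(C)(C)C)c(OC)c1
F7 | step 8 | (3R,3aS,6S,6aR)-3a-hydroxy-3,6-bis(3-methoxy-4-pivaloyloxyphenyl)tetrahydro-1H,3H-furo[3,4-c]furan-1-one | COc1cc([C@H]2OC[C@]3(O)[C@@H](c4ccc(OC(=O)C(C)(C)C)c(OC)c4)OC(=O)[C@H]23)ccc1OC(=O)C(C)(C)C
F8 | step 8 | (3R,3aS,6S,6aR)-3,6-bis(3-methoxy-4-pivaloyloxyphenyl)tetrahydro-1H,3H-furo[3,4-c]furan-1,3a-diol, both anomers | COc1cc([C@H]2OC[C@]3(O)[C@@H](c4ccc(OC(=O)C(C)(C)C)c(OC)c4)OC(O)[C@H]23)ccc1OC(=O)C(C)(C)C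
F9 | step 9 | (3R,3aS,6S,6aR)-3,6-bis(4-hydroxy-3-methoxyphenyl)-3a-(triethylsilyloxy)tetrahydro-1H,3H-furo[3,4-c]furan-1-ol, both anomers | COc1cc([C@H]2OC[C@]3(O[Si](CC)(CC)CC)[C@@H](c4ccc(O)c(OC)c4)OC(O)[C@H]23)ccc1O
F10 | step 9 | 8-O-triethylsilyl-8-hydroxypinoresinol | COc1cc([C@H]2OC[C@]3(O[Si](CC)(CC)CC)[C@@H](c4ccc(O)c(OC)c4)OC[C@H]23)ccc1O
F11 | step 10 | (2S,3R,4S)-4-[(R)-hydroxy(3-methoxy-4-pivaloyloxyphenyl)methyl]-3-(hydroxymethyl)-2-(3-methoxy-4-pivaloyloxyphenyl)-4-(triethylsilyloxy)tetrahydrofuran | COc1cc([C@H]2OC[C@](O[Si](CC)(CC)CC)([C@H](O)c3ccc(OC(=O)C(C)(C)C)c(OC)c3)[C@@H]2CO)ccc1OC(=O)C(C)(C)C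
F12 | step 10 | primary methanesulfonate of F11 | COc1cc([C@H]2OC[C@](O[Si](CC)(CC)CC)([C@H](O)c3ccc(OC(=O)C(C)(C)C)c(OC)c3)[C@@H]2COS(C)(=O)=O)ccc1OC(=O)C(C)(C)C
A1 | alternative 1 | 8-hydroxypinoresinol 4,4'-di-O-benzyl ether | COc1cc([C@H]2OC[C@]3(O)[C@@H](c4ccc(OCc5ccccc5)c(OC)c4)OC[C@H]23)ccc1OCc1ccccc1
A2 | alternative 1 | (7R,8S,7'S,8'R)-1,4-bis(4-benzyloxy-3-methoxyphenyl)-2,3-bis(hydroxymethyl)butane-1,2,4-triol | COc1cc([C@@H](O)[C@@H](CO)[C@](O)(CO)[C@H](O)c2ccc(OCc3ccccc3)c(OC)c2)ccc1OCc1ccccc1
A3 | alternative 2 | C2-symmetric bis-syn-aldol adduct of the succinyl bis-imide | O=C1OC[C@H](Cc2ccccc2)N1C(=O)[C@H]([C@H](O)c1ccc(OCc2ccccc2)c(OC)c1)[C@@H]([C@H](O)c1ccc(OCc2ccccc2)c(OC)c1)C(=O)N1[C@@H](Cc2ccccc2)COC1=O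
A4 | alternative 2 | 1,4-bis[(S)-4-benzyl-2-oxooxazolidin-3-yl]butane-1,4-dione | O=C(CCC(=O)N1[C@@H](Cc2ccccc2)COC1=O)N1[C@@H](Cc2ccccc2)COC1=O
A5 | alternative 2 | 4-benzyloxy-3-methoxybenzaldehyde | COc1cc(C=O)ccc1OCc1ccccc1
A6 | alternative 3 | 8-O-acetyl furofuran with pivalate on the C7 arene and tert-butyldimethylsilyl ether on the C7' arene | COc1cc([C@H]2OC[C@]3(OC(C)=O)[C@@H](c4ccc(OC(=O)C(C)(C)C)c(OC)c4)OC[C@H]23)ccc1O[Si](C)(C)C(C)(C)C
A7 | alternative 3 | chloromethyl ether of the C7 carbinol carrying the C8 acetate, the C9 silyl ether and the (E)-styrene | ClCO[C@H](c1ccc(OC(=O)C(C)(C)C)c(OC)c1)[C@@](OC(C)=O)(CO[Si](C)(C)C(C)(C)C)/C=C/c1ccc(O[Si](C)(C)C(C)(C)C)c(OC)c1
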